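C1 is the methyl-bearing ring-fusion carbon; ring A (five-membered) is C1–C2–C3–C4(OH, isopropyl)–C5 and ring B (seven-membered) is C5–C6(O-aroyl)–C7–C8(methyl)=C9–C10(O-tigloyl)–C1.
Cuts: first the two acyl–O bonds (C10, then C6); C6–OH goes back to a C6 ketone, and the C8=C9/C10–O unit to a C9=C10 alkene whose only allylic hydrogen is H8, because C1 is quaternary.
Enabling feature: in ring B the carbonyl carbon C6 sits between C5 and C7 (an oxyallyl unit) and C1=C10–C9=C8 is a diene, so cutting C1–C5 and C7–C8 opens rings A and B at once to an acyclic chloromethyl ketone.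
Forward order: the chain is joined linearly (C1–C6 from ozonolysis of (S)-terpinen-4-ol, the C1-methyl from Me3Al, C8/C9 and the C8-methyl from (E)-1-bromopropene, C7 from ICH2Cl); rings A and B then close together in one (4+3) step, and the two esters go on last.
Stereochemistry: C4 comes with the terpene; C1, C5 and C8 arise in the cycloaddition under control of C4 and the E,E-diene; C6 from hydride delivered by the C4 hydroxyl; C10 from a suprafacial ene reaction that replaces H8 by oxygen on the same face.

Key step: step 9

Assumption: (S)-terpinen-4-ol and (E)-1-bromoprop-1-ene are used as single isomers; CIP descriptors of ring compounds refer to the locants above, and those at C1, C4 and C5 change along the route only because substituent rankings change, not the geometry.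

Step 1
Reactants: 1 (S)-terpinen-4-ol
Product: 2 (S)-triethyl{[4-methyl-1-(propan-2-yl)cyclohex-3-en-1-yl]oxy}silane
Conditions: Et3SiOTf, 2,6-lutidine, CH2Cl2, 0 °C to rt
Reagents that add atoms: triethylsilyl trifluoromethanesulfonate, CC[Si](CC)(CC)OS(=O)(=O)C(F)(F)F
Why: Silyl triflate/lutidine silylation caps the hindered tertiary alcohol, which later prevents hemiketal formation and O-alkylation by the chloromethyl ketone.

Step 2
Reactants: 2 silyl ether
Product: 4 (3S)-6-oxo-3-(propan-2-yl)-3-(triethylsilyloxy)heptanal, via ozonide 3 (not isolated)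
Conditions: O3, CH2Cl2, −78 °C; then PPh3, −78 °C to rt
Reagents that add atoms: ozone, [O-][O+]=O
Why: Ozonolysis with reductive work-up cleaves the only C=C bond to the methyl ketone (C1) and the aldehyde (C6) without touching the quaternary C4 stereocentre.

Step 3
Reactants: 4 keto aldehyde
Product: 5 (5S)-7,7-dimethoxy-5-(propan-2-yl)-5-(triethylsilyloxy)heptan-2-one
Conditions: HC(OMe)3, CeCl3·7H2O, MeOH, rt
Reagents that add atoms: trimethyl orthoformate, COC(OC)OC; methanol, CO
Why: Under CeCl3/orthoformate an aldehyde is acetalised much faster than a methyl ketone (chemoselective acetalisation), which masks C6 for the basic and organometallic steps that follow.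

Step 4
Reactants: 5 keto acetal
Product: 7 (5S)-7,7-dimethoxy-5-(propan-2-yl)-5-(triethylsilyloxy)hept-1-yne, via enol phosphate 6 (not isolated)
Conditions: LiN(iPr)2, THF, −78 °C; ClP(O)(OEt)2, −78 °C to rt; then LiN(iPr)2 (2.3 equiv), −78 °C to rt; aq NH4Cl
Reagents that add atoms: none
Why: Kinetic deprotonation at the methyl group, O-phosphorylation and base-induced elimination of the enol phosphate (Negishi alkyne synthesis from a methyl ketone) give the terminal alkyne, the acetal and silyl ether being inert to the amide base.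

Step 5
Reactants: 7 alkyne; 8 (E)-1-bromoprop-1-ene
Product: 10 (2E,4E,8S)-10,10-dimethoxy-5-methyl-8-(propan-2-yl)-8-(triethylsilyloxy)deca-2,4-diene, via alkenylalane 9 (not isolated)
Conditions: Me3Al, Cp2ZrCl2 (20 mol %), CH2Cl2, 0 °C to rt; then 8 (3 equiv), Pd(PPh3)4 (5 mol %), ZnCl2 (cat.), THF, rt
Reagents that add atoms: trimethylaluminium, C[Al](C)C
Why: Zirconium-catalysed syn-carboalumination (Negishi) places methyl on the internal carbon and aluminium on the terminus with E geometry, and the palladium/zinc-cocatalysed cross-coupling of the alkenylalane with 8 keeps the geometry of both alkenes.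

Step 6
Reactants: 10 diene acetal
Product: 11 (3S,6E,8E)-6-methyl-3-(propan-2-yl)-3-(triethylsilyloxy)deca-6,8-dienal
Conditions: SiO2, 10% aq oxalic acid, CH2Cl2, rt
Reagents that add atoms: water, O
Why: Dimethyl acetals of aliphatic aldehydes hydrolyse on oxalic acid-doped wet silica (mild acetal hydrolysis), which should spare the hindered tertiary silyl ether and the diene.

Step 7
Reactants: 11 aldehyde
Product: 12 (4S,7E,9E)-1-chloro-7-methyl-4-(propan-2-yl)-4-(triethylsilyloxy)undeca-7,9-dien-2-ol (both C2 epimers)
Conditions: ICH2Cl, MeLi·LiBr, THF/Et2O, −78 °C; AcOH, −78 °C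
Reagents that add atoms: chloroiodomethane, ClCI
Why: Chloromethyllithium formed in situ by lithium–iodine exchange adds to the aldehyde at −78 °C (Barbier-type carbenoid addition) and the cold acid quench keeps the chlorohydrin from closing to the epoxide; the new carbinol centre is erased in step 8.

Step 8
Reactants: 12 chlorohydrin
Product: 13 (4S,7E,9E)-1-chloro-7-methyl-4-(propan-2-yl)-4-(triethylsilyloxy)undeca-7,9-dien-2-one
Conditions: Dess–Martin periodinane, pyridine, CH2Cl2, 0 °C to rt
Reagents that add atoms: none
Why: Dess–Martin oxidation turns the chlorohydrin into the α-chloro ketone under buffered, non-enolising conditions that leave the diene and silyl ether alone.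

Step 9
Reactants: 13 chloromethyl ketone
Product: 15 cis-fused hydroazulen-6-one (1S,4R,5R,8S; C9=C10 alkene; C4 triethylsilyl ether), via oxyallyl cation 14 (not isolated)
Conditions: Et3N (1.5 equiv), CF3CH2OH (0.01 M), 0 °C to rt
Reagents that add atoms: none
Why: Et3N enolises 13 towards C5 and the enol ionises at C7 in the weakly nucleophilic, strongly ionising fluoroalcohol to the oxyallyl cation 14 (C5–C6(O)–C7), which bonds through C5 and C7 to the diene termini C1 and C8, in concert or in two fast steps. The closest known reaction type is the intramolecular (4+3) cycloaddition of oxyallyl cations, generated from α-chloro ketones with amine base in fluorinated alcohols, with tethered 1,3-butadienes. Ring A closes through the three-atom tether C2–C4 as C5 bonds to C1 (5-exo with respect to C1=C10), and ring B is closed by the cycloaddition itself when C7 bonds to C8. C5 and C1 are set by the compact transition state of the Z cation (oxygen syn to C4), which puts C6 and C10 on one face of the new cyclopentane (cis fusion), and by C4, whose isopropyl group, bulkier at the ring than the oxygen-linked silyl ether, sends the C5–C6 bond to the opposite face; C8 is set by suprafacial addition to the E,E-diene, which leaves the C8-methyl cis to C2 and H8 cis to the C1-methyl. The step needs (4+3) closure to win over solvent capture, Favorskii collapse and five- or six-membered cation cyclisation; the substrate offers a short tether that holds C5 over C1, a diene that can reach the s-cis form and a masked C4 hydroxyl that cannot alkylate at C7, and high dilution suppresses intermolecular paths. Bond formation at the fully substituted C1 terminus is the demanding element, and any trans-fused material can be treated with base at this stage because C5 is epimerisable next to the C6 ketone.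

Step 10
Reactants: 15 cycloadduct
Product: 16 cis-fused 4-hydroxy-hydroazulen-6-one (1S,4R,5R,8S; C9=C10 alkene)
Conditions: HF·pyridine, pyridine, THF, 0 °C to rt
Reagents that add atoms: none
Why: Buffered HF·pyridine cleaves the tertiary triethylsilyl ether (fluoride desilylation) without the base that could cause retro-aldol opening or C5 epimerisation of the β-hydroxy ketone.

Step 11
Reactants: 16 hydroxy ketone
Product: 17 cis-fused hydroazulene-4,6-diol (1S,4R,5S,6S,8S; C9=C10 alkene)
Conditions: Me4NBH(OAc)3, MeCN/AcOH (1:1), −30 to 0 °C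
Reagents that add atoms: none
Why: In the Evans–Saksena reduction the C4 hydroxyl exchanges onto boron and delivers hydride intramolecularly to C6 from the face of ring B on which the C4 branch lies, so the new C6 hydroxyl ends up cis to H5 (6S).

Step 12
Reactants: 18 4-hydroxybenzoic acid
Product: 20 4-(tert-butyldimethylsilyloxy)benzoic acid, via silyl ester 19 (not isolated)
Conditions: tBuMe2SiCl (2.2 equiv), imidazole, DMF, rt; then AcOH, THF/H2O, rt
Reagents that add atoms: tert-butyldimethylsilyl chloride, CC(C)(C)[Si](C)(C)Cl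
Why: Silylation of both acidic sites followed by hydrolysis of the labile silyl ester leaves the aryl silyl ether (standard phenol protection).

Step 13
Reactants: 17 diol; 20 protected acid
Product: 21 C6 4-(tert-butyldimethylsilyloxy)benzoate of 17 (1S,4R,5S,6S,8S)
Conditions: 20, 2,4,6-Cl3C6H2COCl, Et3N, THF, rt; then 17, DMAP, toluene, rt
Reagents that add atoms: none
Why: Yamaguchi esterification acylates the secondary C6 hydroxyl, the tertiary, isopropyl-flanked C4 hydroxyl being too hindered to compete.

Step 14
Reactants: 21 C6 ester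
Product: 23 C10 allylic alcohol with C8=C9 alkene (1R,4R,5S,6S,10R), via hydroperoxide 22 (not isolated)
Conditions: O2, visible light, tetraphenylporphyrin (cat.), CH2Cl2, 0 °C; then PPh3
Reagents that add atoms: dioxygen, O=O
Why: In the Schenck ene reaction of singlet oxygen H8 is the only allylic hydrogen, so oxygen must bond to C10 while the alkene moves to C8=C9, and because the process is suprafacial the oxygen arrives on the face that carried H8, cis to the C1-methyl (10R); PPh3 then reduces the hydroperoxide in the same flask.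

Step 15
Reactants: 23 allylic alcohol; 24 tiglic acid
Product: 25 C10 tiglate of 23 (1R,4R,5S,6S,10R)
Conditions: 24, 2,4,6-Cl3C6H2COCl, Et3N, toluene, rt; then 23, DMAP, toluene, 60 °C
Reagents that add atoms: none
Why: Yamaguchi esterification acylates the secondary allylic C10 hydroxyl with the E-configured acid unchanged, the tertiary C4 hydroxyl again staying free.

Step 16
Reactants: 25 silyl-protected diester
Product: 26 target compound (1R,4R,5S,6S,10R)
Conditions: Bu4NF, AcOH, THF, 0 °C
Reagents that add atoms: none
Why: Acetic acid-buffered fluoride cleaves the aryl silyl ether far faster than it attacks either ester (fluoride desilylation), which releases the phenol.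

Compound list
1 | (S)-terpinen-4-ol, (1S)-4-methyl-1-(propan-2-yl)cyclohex-3-en-1-ol | CC1=CC[C@](O)(C(C)C)CC1 | starting material
2 | (S)-triethyl{[4-methyl-1-(propan-2-yl)cyclohex-3-en-1-yl]oxy}silane | CC1=CC[C@](O[Si](CC)(CC)CC)(C(C)C)CC1 | intermediate
3 | ozonide of 2 (1,2,4-trioxolane across the former alkene carbons; carbinol centre unchanged; new acetal carbons not defined) | CC1(OO2)CC[C@@](O[Si](CC)(CC)CC)(C(C)C)CC2O1 | intermediate (not isolated)
4 | (3S)-6-oxo-3-(propan-2-yl)-3-(triethylsilyloxy)heptanal | O=CC[C@](O[Si](CC)(CC)CC)(C(C)C)CCC(C)=O | intermediate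
5 | (5S)-7,7-dimethoxy-5-(propan-2-yl)-5-(triethylsilyloxy)heptan-2-one | COC(OC)C[C@](O[Si](CC)(CC)CC)(C(C)C)CCC(C)=O | intermediate
6 | diethyl (5S)-7,7-dimethoxy-5-(propan-2-yl)-5-(triethylsilyloxy)hept-1-en-2-yl phosphate | COC(OC)C[C@](O[Si](CC)(CC)CC)(C(C)C)CCC(=C)OP(=O)(OCC)OCC | intermediate (not isolated)
7 | (5S)-7,7-dimethoxy-5-(propan-2-yl)-5-(triethylsilyloxy)hept-1-yne | COC(OC)C[C@](O[Si](CC)(CC)CC)(C(C)C)CCC#C | intermediate
8 | (E)-1-bromoprop-1-ene | C/C=C/Br | starting material
9 | (E)-alkenyldimethylalane from 7: methyl on the internal alkene carbon, AlMe2 on the terminus and cis to that methyl, carbinol centre S | COC(OC)C[C@](O[Si](CC)(CC)CC)(C(C)C)CC/C(C)=C/[Al](C)C | intermediate (not isolated)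
10 | (2E,4E,8S)-10,10-dimethoxy-5-methyl-8-(propan-2-yl)-8-(triethylsilyloxy)deca-2,4-diene | COC(OC)C[C@](O[Si](CC)(CC)CC)(C(C)C)CC/C(C)=C/C=C/C | intermediate
11 | (3S,6E,8E)-6-methyl-3-(propan-2-yl)-3-(triethylsilyloxy)deca-6,8-dienal | O=CC[C@](O[Si](CC)(CC)CC)(C(C)C)CC/C(C)=C/C=C/C | intermediate
12 | (4S,7E,9E)-1-chloro-7-methyl-4-(propan-2-yl)-4-(triethylsilyloxy)undeca-7,9-dien-2-ol, both C2 epimers | ClCC(O)C[C@](O[Si](CC)(CC)CC)(C(C)C)CC/C(C)=C/C=C/C | intermediate
13 | (4S,7E,9E)-1-chloro-7-methyl-4-(propan-2-yl)-4-(triethylsilyloxy)undeca-7,9-dien-2-one (cycloaddition precursor) | ClCC(=O)C[C@](O[Si](CC)(CC)CC)(C(C)C)CC/C(C)=C/C=C/C | intermediate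
14 | oxyallyl cation (zwitterion) C5–C6(O)–C7 from 13, drawn as the Z form with oxygen syn to C4 | [CH2+]/C([O-])=C/[C@](O[Si](CC)(CC)CC)(C(C)C)CC/C(C)=C/C=C/C | intermediate (not isolated)
15 | (1S,4R,5R,8S)-1,8-dimethyl-4-(propan-2-yl)-4-(triethylsilyloxy) cis-fused hydroazulen-6-one with C9=C10 alkene; H5 and C1-methyl cis, C4–O cis to the C5–C6 bond, C8-methyl trans to C1-methyl | C1=C[C@@H](C)CC(=O)[C@@H]2[C@@]1(C)CC[C@@]2(O[Si](CC)(CC)CC)C(C)C | intermediate
16 | (1S,4R,5R,8S)-4-hydroxy-1,8-dimethyl-4-(propan-2-yl) cis-fused hydroazulen-6-one with C9=C10 alkene | C1=C[C@@H](C)CC(=O)[C@@H]2[C@@]1(C)CC[C@@]2(O)C(C)C | intermediate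
17 | (1S,4R,5S,6S,8S)-1,8-dimethyl-4-(propan-2-yl) cis-fused hydroazulene-4,6-diol with C9=C10 alkene; C6–OH cis to H5 | C1=C[C@@H](C)C[C@H](O)[C@@H]2[C@@]1(C)CC[C@@]2(O)C(C)C | intermediate
18 | 4-hydroxybenzoic acid | O=C(O)c1ccc(O)cc1 | starting material
19 | tert-butyldimethylsilyl 4-(tert-butyldimethylsilyloxy)benzoate | CC(C)(C)[Si](C)(C)OC(=O)c1ccc(O[Si](C)(C)C(C)(C)C)cc1 | intermediate (not isolated)
20 | 4-(tert-butyldimethylsilyloxy)benzoic acid | O=C(O)c1ccc(O[Si](C)(C)C(C)(C)C)cc1 | intermediate
21 | C6 4-(tert-butyldimethylsilyloxy)benzoate of 17 (1S,4R,5S,6S,8S), C4–OH free | C1=C[C@@H](C)C[C@H](OC(=O)c3ccc(O[Si](C)(C)C(C)(C)C)cc3)[C@@H]2[C@@]1(C)CC[C@@]2(O)C(C)C | intermediate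
22 | C10 hydroperoxide (1R,4R,5S,6S,10R) with C8=C9 alkene; OOH cis to C1-methyl | OO[C@@H]1C=C(C)C[C@H](OC(=O)c3ccc(O[Si](C)(C)C(C)(C)C)cc3)[C@@H]2[C@@]1(C)CC[C@@]2(O)C(C)C | intermediate (not isolated)
23 | C10 allylic alcohol (1R,4R,5S,6S,10R) with C8=C9 alkene | O[C@@H]1C=C(C)C[C@H](OC(=O)c3ccc(O[Si](C)(C)C(C)(C)C)cc3)[C@@H]2[C@@]1(C)CC[C@@]2(O)C(C)C | intermediate
24 | tiglic acid, (E)-2-methylbut-2-enoic acid | C/C=C(\C)C(=O)O | starting material
25 | C10 tiglate, C6 4-(tert-butyldimethylsilyloxy)benzoate (1R,4R,5S,6S,10R) | C/C=C(\C)C(=O)O[C@@H]1C=C(C)C[C@H](OC(=O)c3ccc(O[Si](C)(C)C(C)(C)C)cc3)[C@@H]2[C@@]1(C)CC[C@@]2(O)C(C)C | intermediate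
26 | CNP0273650.9: C10 tiglate, C6 4-hydroxybenzoate, C4 tertiary alcohol (1R,4R,5S,6S,10R) | C/C=C(\C)C(=O)O[C@@H]1C=C(C)C[C@H](OC(=O)c2ccc(O)cc2)[C@@H]2[C@@]1(C)CC[C@@]2(O)C(C)C | target

Total steps: 16. Longest linear sequence: 15 steps (steps 1–11 and 13–16); step 12 is a one-step side branch.

Steps most likely to fail

Step 9. The unstabilised cation may be captured by the solvent or collapse by the Favorskii path before it bonds to the crowded C1 terminus. The diene may also react from its s-trans form, so that the zwitterion closes a five- or six-membered ring instead, and the enol may lose the C4 silyloxy group by β-elimination. If ring closure becomes stepwise, facial, fusion and C8 selectivity may erode, and an error at C8 would be carried into C10. The fallback sets out from aldehyde 11 and returns at 15. LiCHCl2 (from CH2Cl2 and LiN(iPr)2, THF, −78 °C) is added to 11 to give the dichloromethyl carbinol F1, and Dess–Martin oxidation gives the dichloromethyl ketone F2. Et3N in CF3CH2OH then generates a chlorine-stabilised, longer-lived oxyallyl cation, the kind that is most dependable in amine/fluoroalcohol (4+3) chemistry. The resulting C7-chloro cycloadduct F3 is dechlorinated with Zn and NH4Cl in MeOH to 15.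

Step 14. A cis-disubstituted alkene accepts singlet oxygen slowly, approach to C10 is neopentyl, and the trisubstituted alkene of the product can be photooxygenated further, so conversion and over-oxidation may not be separable. The fallback sets out from diol 17 and returns at 23. mCPBA (NaHCO3, CH2Cl2, 0 °C) should epoxidise the exposed face, cis to H8 and the C6 hydroxyl, to the 9,10-epoxide F4. Diethylaluminium 2,2,6,6-tetramethylpiperidide (from Et2AlCl and lithium 2,2,6,6-tetramethylpiperidide, toluene, 0 °C) removes the β-hydrogen syn to the epoxide oxygen. This opens the epoxide to the allylic triol F5, with the C8=C9 alkene and the C10 hydroxyl on the required face. Yamaguchi acylation with 20 at the less hindered C6 hydroxyl (C10 is neopentyl) then gives 23.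

Step 11. The hindered tertiary C4 hydroxyl may exchange onto boron too slowly or deliver hydride to the wrong carbonyl face, and the β-hydroxy ketone 16 may undergo retro-aldol cleavage in the meantime. The fallback sets out from 15 and returns at 21. NaBH4 in MeOH should reduce the silyl-protected ketone from the face away from the C4 substituents to the 6-epi alcohol F6. Mitsunobu esterification with 20 (PPh3, diisopropyl azodicarboxylate, toluene) inverts C6 and installs the aroyl group in one operation to give the silyl-protected ester F7. HF·pyridine then removes the C4 triethylsilyl group to give 21.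

Further compounds
F1 | step 9 | (4S,7E,9E)-1,1-dichloro-7-methyl-4-(propan-2-yl)-4-(triethylsilyloxy)undeca-7,9-dien-2-ol, both C2 epimers | ClC(Cl)C(O)C[C@](O[Si](CC)(CC)CC)(C(C)C)CC/C(C)=C/C=C/C
F2 | step 9 | (4S,7E,9E)-1,1-dichloro-7-methyl-4-(propan-2-yl)-4-(triethylsilyloxy)undeca-7,9-dien-2-one | ClC(Cl)C(=O)C[C@](O[Si](CC)(CC)CC)(C(C)C)CC/C(C)=C/C=C/C
F3 | step 9 | C7-chloro derivative of cycloadduct 15, both C7 epimers | C1=C[C@@H](C)C(Cl)C(=O)[C@@H]2[C@@]1(C)CC[C@@]2(O[Si](CC)(CC)CC)C(C)C
F4 | step 14 | 9,10-epoxide of diol 17, epoxide oxygen cis to the C1-methyl, H8 and the C6 hydroxyl | O1[C@@H]2[C@H]1[C@@H](C)C[C@H](O)[C@@H]3[C@@]2(C)CC[C@@]3(O)C(C)C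
F5 | step 14 | (1R,4R,5S,6S,10R)-4,6,10-triol with C8=C9 alkene | O[C@@H]1C=C(C)C[C@H](O)[C@@H]2[C@@]1(C)CC[C@@]2(O)C(C)C
F6 | step 11 | 6-epi alcohol from 15 (C6–OH trans to H5), C4 triethylsilyl ether | C1=C[C@@H](C)C[C@@H](O)[C@@H]2[C@@]1(C)CC[C@@]2(O[Si](CC)(CC)CC)C(C)C
F7 | step 11 | C4 triethylsilyl ether of ester 21 | C1=C[C@@H](C)C[C@H](OC(=O)c3ccc(O[Si](C)(C)C(C)(C)C)cc3)[C@@H]2[C@@]1(C)CC[C@@]2(O[Si](CC)(CC)CC)C(C)C
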